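A direct plan would O-alkylate 2,4-dibromophenol A1 to the aryloxyacetone A2 and build ring A around it by condensation with sodium nitromalonaldehyde A3, giving nitrophenol A4.
It would then methylate, reduce to aniline A5, brominate twice ortho to nitrogen to give the 2,6-dibromoaniline A6, and close with a Sandmeyer bromination.
Its weakest steps would be:
- the ring-forming condensation, which would leave closure of ring A to an unsymmetrical ketone that must react at both α-carbons with a shock-sensitive salt while self-condensation competes;
- the nitro group as placeholder for one bromine, which would spend reduction, bromination and diazotisation without adding to the skeleton, the bromination having to enter the crowded carbon between NH2 and O-aryl;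
- the final radical bromodediazoniation of a 2,6-dibromoaniline, prone to hydrodediazoniation, which would fall on the most valuable intermediate.

The new route cuts one bond, O–C1' between the ether oxygen and ring B, and closes no ring.
Ring A (C1 OMe, C2 O-aryl, C3–C5 Br, C6 H) is guaiacol and is finished first: while the oxygen on C2 is still a free hydroxyl, its ortho (C3) and para (C5) carbons and the carbon para to OMe (C4) take up all three bromines at once.
Ring B arrives last as an aryl cation equivalent on trivalent iodine, a polarity reversal that needs no transition metal.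
This is possible because C1', with Br on C2' and C4', is the electron-poor, ortho-substituted ipso carbon that an iodonium salt hands to a phenoxide.
No ring closure, nitrogen placeholder or diazonium salt remains.

Key step: step 3

Assumption: guaiacol, 2,4-dibromo-1-iodobenzene and 1,3,5-trimethoxybenzene are taken as commercial, and direct tribromination of guaiacol is taken to give the 4,5,6-isomer as in its classical exhaustive halogenation.

Step 1
Reactants: 1 guaiacol (2-methoxyphenol)
Product: 4 2,3,4-tribromo-6-methoxyphenol (4,5,6-tribromoguaiacol), via 4-bromo-2-methoxyphenol 2 (not isolated), via 2,4-dibromo-6-methoxyphenol 3 (not isolated)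
Conditions: Br2 (3.1 equiv), AcOH, 10 °C to 25 °C; aq. NaHSO3; recrystallisation
Reagents that add atoms: bromine, BrBr
Why: Electrophilic aromatic bromination under control of the free hydroxyl, which directs to its para (ring A C5) and ortho (C3) carbons, while the methoxy group directs to its para carbon (C4); the remaining C6–H is meta to the hydroxyl on a ring already carrying three bromines, so substitution should stop at the tribromide.

Step 2
Reactants: 5 2,4-dibromo-1-iodobenzene; 6 1,3,5-trimethoxybenzene
Product: 8 (2,4-dibromophenyl)(2,4,6-trimethoxyphenyl)iodonium p-toluenesulfonate, via hydroxy(tosyloxy)iodoarene 7 (not isolated)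
Conditions: mCPBA (1.1 equiv), TsOH·H2O (1.05 equiv), MeCN, 77 °C; then 6 (1.05 equiv), 77 °C to 20 °C; Et2O trituration
Reagents that add atoms: p-toluenesulfonic acid monohydrate, Cc1ccc(cc1)S(=O)(=O)O.O (tosylate of 7 and 8); 3-chloroperbenzoic acid, OOC(=O)c1cccc(Cl)c1 (hydroxyl oxygen of 7 only, lost again as water)
Why: One-pot peracid oxidation of the aryl iodide to the hydroxy(tosyloxy)iodoarene 7, then electrophilic aromatic substitution of the strongly activated 1,3,5-trimethoxybenzene (three equivalent C–H positions) at trivalent iodine, is the standard synthesis of aryl(2,4,6-trimethoxyphenyl)iodonium tosylates, and aryl bromides are inert to the peracid.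

Step 3
Reactants: 4 2,3,4-tribromo-6-methoxyphenol; 8 (2,4-dibromophenyl)(2,4,6-trimethoxyphenyl)iodonium p-toluenesulfonate
Product: 11 1,2,3-tribromo-4-(2,4-dibromophenoxy)-5-methoxybenzene, via potassium 2,3,4-tribromo-6-methoxyphenolate 9 (not isolated), via aryloxy(diaryl)iodane 10 (not isolated)
Conditions: t-BuOK (1.0 equiv), THF, 0 °C, 15 min; then 8 (1.2 equiv), 40 to 60 °C
Reagents that add atoms: potassium tert-butoxide, CC(C)(C)[O-].[K+] (potassium of 9 only, lost again as potassium p-toluenesulfonate)
Why: Ligand coupling on trivalent iodine: phenoxide 9 displaces tosylate from 8 to give the T-shaped aryloxy(diaryl)iodane 10, and the oxygen then attacks the ipso carbon C1' of the 2,4-dibromophenyl ligand in a three-centre reductive elimination that forms O–C1' and releases 2-iodo-1,3,5-trimethoxybenzene as iodine falls from trivalent to monovalent. The closest known reaction type is the metal-free O-arylation of phenoxides, including ortho-disubstituted and polybrominated ones, with diaryliodonium salts and with aryl(2,4,6-trimethoxyphenyl)iodonium tosylates. No ring is closed and no stereocentre is formed. Three selectivities are needed: transfer of ring B and not of the auxiliary, which the electron-poor, ortho-brominated C1' (better able to take up negative charge in the transition state and favoured by the ortho effect) secures against the electron-rich trimethoxyphenyl ipso carbon; O- over C-arylation, which is forced because both ortho carbons and the para carbon of the phenoxide oxygen (C1, C3, C5 of ring A) are substituted; and survival of five C–Br bonds, which follows from the absence of any transition metal or reductant. One equivalent of base on a phenol whose pKa should lie near 7 leaves no strong base to deprotonate C6'–H of 8 and start an aryne pathway.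

Compound list

1 | guaiacol (2-methoxyphenol) | COc1ccccc1O | starting material
2 | 4-bromo-2-methoxyphenol | COc1cc(Br)ccc1O | intermediate (not isolated)
3 | 2,4-dibromo-6-methoxyphenol (4,6-dibromoguaiacol) | COc1cc(Br)cc(Br)c1O | intermediate (not isolated)
4 | 2,3,4-tribromo-6-methoxyphenol (4,5,6-tribromoguaiacol) | COc1cc(Br)c(Br)c(Br)c1O | intermediate
5 | 2,4-dibromo-1-iodobenzene | Brc1ccc(I)c(Br)c1 | starting material
6 | 1,3,5-trimethoxybenzene | COc1cc(OC)cc(OC)c1 | starting material
7 | 2,4-dibromo-1-[hydroxy(tosyloxy)iodo]benzene | OI(OS(=O)(=O)c1ccc(C)cc1)c1ccc(Br)cc1Br | intermediate (not isolated)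
8 | (2,4-dibromophenyl)(2,4,6-trimethoxyphenyl)iodonium p-toluenesulfonate | COc1cc(OC)c([I+]c2ccc(Br)cc2Br)c(OC)c1.Cc1ccc(cc1)S(=O)(=O)[O-] | intermediate
9 | potassium 2,3,4-tribromo-6-methoxyphenolate | COc1cc(Br)c(Br)c(Br)c1[O-].[K+] | intermediate (not isolated)
10 | (2,4-dibromophenyl)(2,3,4-tribromo-6-methoxyphenoxy)(2,4,6-trimethoxyphenyl)iodane | COc1cc(Br)c(Br)c(Br)c1OI(c1ccc(Br)cc1Br)c1c(OC)cc(OC)cc1OC | intermediate (not isolated)
11 | 1,2,3-tribromo-4-(2,4-dibromophenoxy)-5-methoxybenzene | COc1cc(Br)c(Br)c(Br)c1Oc1ccc(Br)cc1Br | target

Total step count: 3. Longest linear sequence: 2 (step 1 then step 3, or step 2 then step 3).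

Steps most likely to fail:

Step 3. Ligand coupling may be slow because phenoxide 9 is a weak nucleophile flanked by OMe and Br, so that decomposition of 8 or transfer of the auxiliary aryl group could take over. The fallback sets out from 4 and returns at 11. Nucleophilic aromatic substitution of 4 on 2-bromo-1-fluoro-4-nitrobenzene (K2CO3, DMF, 80 °C) should give 1,2,3-tribromo-4-(2-bromo-4-nitrophenoxy)-5-methoxybenzene F1. Fe powder and NH4Cl in EtOH/H2O should reduce it to 3-bromo-4-(2,3,4-tribromo-6-methoxyphenoxy)aniline F2 without touching C–Br. t-BuONO and CuBr2 in MeCN should then convert this aniline through 3-bromo-4-(2,3,4-tribromo-6-methoxyphenoxy)benzenediazonium bromide F3 into 11. This costs two further steps and brings back a Sandmeyer reaction, but on an unhindered aniline whose nitrogen is para to the ether oxygen.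

Step 1. Bromination may not stop cleanly: the third bromine could enter ortho to the methoxy group instead of para to it, or a fourth could follow, giving isomers that are hard to separate. The fallback sets out from 1 and returns at 4, with each bromine entering under a single directing group. Acetylation (Ac2O, pyridine) should give 2-methoxyphenyl acetate F4. Bromination (Br2, AcOH) para to the now dominant methoxy group should give 5-bromo-2-methoxyphenyl acetate F5. Hydrolysis (NaOH, MeOH/H2O, then HCl) should give 5-bromo-2-methoxyphenol F6. Br2 (2 equiv, AcOH) should then fill the ortho and para carbons of the free hydroxyl to give 4.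

Step 2. The electron-rich arene 6 may be oxidised or arylated more than once instead of attacking the iodane cleanly, or the salt may fail to crystallise. The fallback sets out from 5 and returns at 11. Oxidation of 5 with mCPBA and BF3·OEt2 in CH2Cl2, followed by (2,4-dibromophenyl)boronic acid, should give by ipso substitution at boron the symmetric bis(2,4-dibromophenyl)iodonium tetrafluoroborate F7. This salt carries no auxiliary and would replace 8 under the conditions of step 3, giving 11 and returning 5 for re-use.

Further compounds
F1 | step 3 | 1,2,3-tribromo-4-(2-bromo-4-nitrophenoxy)-5-methoxybenzene | COc1cc(Br)c(Br)c(Br)c1Oc1ccc(cc1Br)[N+](=O)[O-]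
F2 | step 3 | 3-bromo-4-(2,3,4-tribromo-6-methoxyphenoxy)aniline | COc1cc(Br)c(Br)c(Br)c1Oc1ccc(N)cc1Br
F3 | step 3 | 3-bromo-4-(2,3,4-tribromo-6-methoxyphenoxy)benzenediazonium bromide | COc1cc(Br)c(Br)c(Br)c1Oc1ccc(cc1Br)[N+]#N.[Br-]
F4 | step 1 | 2-methoxyphenyl acetate | COc1ccccc1OC(C)=O
F5 | step 1 | 5-bromo-2-methoxyphenyl acetate | COc1ccc(Br)cc1OC(C)=O
F6 | step 1 | 5-bromo-2-methoxyphenol | COc1ccc(Br)cc1O
F7 | step 2 | bis(2,4-dibromophenyl)iodonium tetrafluoroborate | Brc1ccc([I+]c2ccc(Br)cc2Br)c(Br)c1.F[B-](F)(F)F
A1 | direct plan | 2,4-dibromophenol | Oc1ccc(Br)cc1Br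
A2 | direct plan | 1-(2,4-dibromophenoxy)propan-2-one | CC(=O)COc1ccc(Br)cc1Br
A3 | direct plan | sodium nitromalonaldehyde | O=CC(C=O)=[N+]([O-])[O-].[Na+]
A4 | direct plan | 2-(2,4-dibromophenoxy)-4-nitrophenol | Oc1ccc(cc1Oc1ccc(Br)cc1Br)[N+](=O)[O-]
A5 | direct plan | 3-(2,4-dibromophenoxy)-4-methoxyaniline | COc1ccc(N)cc1Oc1ccc(Br)cc1Br
A6 | direct plan | 2,6-dibromo-3-(2,4-dibromophenoxy)-4-methoxyaniline | COc1cc(Br)c(N)c(Br)c1Oc1ccc(Br)cc1Br
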